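Leoligin is disconnected at the two exocyclic bonds C3–C9 and C4–C7' of its oxolane ring (O1, C2–C5). These bonds are cis to one another and trans to the aryl group on C2, which is what a cis-annulation across the C3=C4 bond of an (S)-5-aryl butenolide, anti to the aryl group, would leave. One sensitised [2+2] photocycloaddition of that butenolide with the TBS enol ether of (3,4-dimethoxyphenyl)acetaldehyde forms both bonds and both stereocentres. The surplus C9–C7' bond of the cyclobutane is then cut by alkoxy-radical β-scission. Reduction, acid-mediated re-closure at C2 and a Mitsunobu angelate esterification finish the synthesis.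

Key step: step 5

**Remarks on the chemistry (valid for all steps)**

- Numbering: oxolane ring of the target O1, C2 (aryl), C3, C4, C5; C9 is the CH2O carbon on C3, C7' the benzylic carbon on C4. The same labels are used for these atoms in every intermediate.
- Assumption: enol ether 8 is formed and used as an E/Z mixture (the E isomer is drawn), since the triplet state in step 5 loses the alkene geometry.
- Sensitiser: Ir(dFppy)3, tris[2-(2,4-difluorophenyl)pyridinato]iridium, a neutral complex of trivalent iridium, is chosen for step 5. Its triplet energy is adequate for a styrene-type chromophore but its excited state is only weakly oxidising. Both partners carry veratryl groups and 8 is an easily oxidised enol ether, so a strongly oxidising sensitiser or an aromatic ketone would open radical-cation or hydrogen-abstraction channels.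
- Partners: the bulky TBS group is kept because it raises the facial bias of the attacking radical. Enol ether 8 is distilled free of amine, because base would racemise 6. No Lewis acid is used, because it would trigger a Mukaiyama–Michael addition that joins C7', not C9, to C3. Butenolide 6 is the limiting reagent at high concentration, since unproductive triplet decay only regenerates 8.
- Stereochemical bookkeeping: C2 of 6 acts as a relay. It directs the face in step 5 and is re-formed in step 9. A syn cycloadduct would therefore end as the enantiomer of the target, so diastereomers are removed at 11 or, at the latest, at 12.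

**Route**

Step 1
Reactants: 1 4-(3,4-dimethoxyphenyl)-4-oxobutanoic acid
Product: 3 (5S)-5-(3,4-dimethoxyphenyl)oxolan-2-one, via hydroxy acid 2 (not isolated)
Conditions: RuCl(p-cymene)[(S,S)-TsDPEN] (1 mol %), HCO2H/Et3N (5:2), 40 °C; lactonisation completed by stirring the extract with aq. citric acid, rt
Reagents that add atoms: none
Why: Noyori-type asymmetric transfer hydrogenation of an aryl ketone, in which the (S,S)-ligand and the CH/π contact between the p-cymene ring and the veratryl group fix hydride delivery to one ketone face and should give the (S)-carbinol, which closes to the γ-lactone by acyl substitution at the carboxyl group without touching the C–O bond of the stereocentre.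

Step 2
Reactants: 3 (5S)-5-(3,4-dimethoxyphenyl)oxolan-2-one
Product: 4 (5S)-5-(3,4-dimethoxyphenyl)-3-(phenylselanyl)oxolan-2-one (both C3 epimers)
Conditions: LiN(iPr)2 (1.05 equiv), THF, −78 °C; PhSeBr (1.1 equiv), −78 °C; aq. NH4Cl
Reagents that add atoms: phenylselanyl bromide, Br[Se]c1ccccc1
Why: Kinetic lithium enolate formation at the only acidic position of the lactone followed by electrophilic α-selenenylation; the new centre at the α-carbon is of no consequence because step 3 removes it, and the benzylic stereocentre is not involved.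

Step 3
Reactants: 4 (5S)-5-(3,4-dimethoxyphenyl)-3-(phenylselanyl)oxolan-2-one
Product: 6 (5S)-5-(3,4-dimethoxyphenyl)furan-2(5H)-one, via selenoxide 5 (not isolated)
Conditions: 30% H2O2 (3 equiv), CH2Cl2, 0 °C to rt; pH 7 buffer wash, short silica plug, no amine at any point; enantiopurity checked by chiral HPLC and the material used promptly
Reagents that add atoms: none
Why: Selenoxide syn-elimination, in which oxidation at selenium is followed by a five-centre elimination whose only syn β-hydrogens lie on the ring CH2, so the double bond enters conjugation with the carbonyl group, while the neutral to weakly acidic medium should leave the doubly activated benzylic C–H unexchanged.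

Step 4
Reactants: 7 (3,4-dimethoxyphenyl)acetaldehyde
Product: 8 tert-butyl{[2-(3,4-dimethoxyphenyl)ethenyl]oxy}dimethylsilane (E/Z mixture)
Conditions: TBSOTf (1.2 equiv), Et3N (1.5 equiv), CH2Cl2, 0 °C; cold aq. NaHCO3, then bulb-to-bulb distillation to remove all amine
Reagents that add atoms: tert-butyldimethylsilyl trifluoromethanesulfonate, CC(C)(C)[Si](C)(C)OS(=O)(=O)C(F)(F)F
Why: Soft enolisation, in which O-silylation of the aldehyde gives a silyloxocarbenium ion that triethylamine deprotonates at the benzylic carbon to the aryl-conjugated silyl enol ether; no stereocentre is formed.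

Step 5
Reactants: 6 (5S)-5-(3,4-dimethoxyphenyl)furan-2(5H)-one; 8 tert-butyl{[2-(3,4-dimethoxyphenyl)ethenyl]oxy}dimethylsilane
Product: 9 (1R,4S,5S)-6-[(tert-butyldimethylsilyl)oxy]-4,7-bis(3,4-dimethoxyphenyl)-3-oxabicyclo[3.2.0]heptan-2-one (mixture of C6 and C7 epimers)
Conditions: Ir(dFppy)3 (1 mol %), 8 (2.5 equiv, two portions), degassed CH2Cl2 (0.4 M in 6), 427 nm LEDs, 0 °C; chromatography on neutral silica
Reagents that add atoms: none
Why: Proposed new method: energy transfer from the excited iridium sensitiser (triplet energy near 60 kcal/mol, too low for the lactone chromophore) should populate only the triplet of the aryl enol ether 8, a 1,2-biradical whose nucleophilic α-silyloxy carbon C9 adds to the electron-poor β-carbon C3 of 6, and the resulting triplet 1,4-biradical (benzylic at C7', α-acyl at C4) closes the C4–C7' bond after spin inversion. The closest known reaction types are the energy-transfer [2+2] cycloaddition of styrenes and the [2+2] photocycloaddition of 5-substituted furan-2(5H)-ones with alkenes; what has not been shown is the intermolecular capture of an acyclic aryl enol ether triplet by a butenolide. The cyclobutane ring is closed stepwise, by intermolecular radical addition followed by recombination of the 1,4-biradical, and cis fusion to the lactone is the only outcome the five-membered ring tolerates. C3 is set by attack on the face of 6 opposite the C2 aryl group, which sits on the carbon next to the one attacked, C4 follows from the cis ring fusion, and C9 and C7' form without control and are erased in step 7. The step needs regioselectivity (C9 to C3, C7' to C4), which radical polarity and the stabilisation of both radical centres of the intermediate should secure, and anti facial selectivity, which the C2 aryl group and the bulky tert-butyldimethylsilyl group should secure. The neutral, amine-free medium and the weakly oxidising sensitiser should keep C2 from racemising and the veratryl groups out of radical-cation pathways.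

Step 6
Reactants: 9 (1R,4S,5S)-6-[(tert-butyldimethylsilyl)oxy]-4,7-bis(3,4-dimethoxyphenyl)-3-oxabicyclo[3.2.0]heptan-2-one
Product: 10 (1R,4S,5R)-6-hydroxy-4,7-bis(3,4-dimethoxyphenyl)-3-oxabicyclo[3.2.0]heptan-2-one (C6 and C7 epimers)
Conditions: Bu4NF (1.2 equiv), AcOH (1.2 equiv), THF, 0 °C to rt
Reagents that add atoms: none
Why: Fluoride-induced desilylation driven by Si–F bond formation, buffered with acetic acid so that the lactone stays closed; the ring-fusion centres cannot epimerise because a trans-fused bicyclo[3.2.0] skeleton is prohibitively strained.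

Step 7
Reactants: 10 (1R,4S,5R)-6-hydroxy-4,7-bis(3,4-dimethoxyphenyl)-3-oxabicyclo[3.2.0]heptan-2-one
Product: 11 (2S,3S,4R)-4-(3,4-dimethoxybenzyl)-2-(3,4-dimethoxyphenyl)-5-oxooxolane-3-carbaldehyde
Conditions: [Ir(dF(CF3)ppy)2(5,5'-d(CF3)bpy)]PF6 (2 mol %), 2,4,6-triisopropylbenzenethiol (20 mol %), 2,4,6-collidine (50 mol %), CH2Cl2 (0.05 M), 450 nm LEDs, rt; fast silica filtration, minor diastereomers removed, used the same day
Reagents that add atoms: none
Why: Photoredox proton-coupled electron transfer ring opening of a cyclic alcohol, in which the excited iridium complex oxidises the electron-rich arene on C7', collidine takes the hydroxyl proton, and the alkoxy radical undergoes strain-driven β-scission of C9–C7' toward the benzylic radical (cleavage of C9–C3 would give an unstabilised radical), which the thiol reduces by hydrogen atom transfer, so that C9 and C7' lose their stereogenicity while C3 and C4 are untouched.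

Step 8
Reactants: 11 (2S,3S,4R)-4-(3,4-dimethoxybenzyl)-2-(3,4-dimethoxyphenyl)-5-oxooxolane-3-carbaldehyde
Product: 12 (2R,3R)-2-(3,4-dimethoxybenzyl)-3-[(S)-(3,4-dimethoxyphenyl)(hydroxy)methyl]butane-1,4-diol
Conditions: LiAlH4 (4 equiv), THF, −20 °C to rt, inverse addition; aq. NaOH work-up; chromatography to diastereomeric purity
Reagents that add atoms: none
Why: Hydride reduction (LiAlH4) of the aldehyde and of the lactone to the triol with C2, C3 and C4 untouched, the fast low-temperature hydride addition outrunning enolisation of the β-acyloxy aldehyde.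

Step 9
Reactants: 12 (2R,3R)-2-(3,4-dimethoxybenzyl)-3-[(S)-(3,4-dimethoxyphenyl)(hydroxy)methyl]butane-1,4-diol
Product: 13 [(2S,3R,4R)-4-(3,4-dimethoxybenzyl)-2-(3,4-dimethoxyphenyl)oxolan-3-yl]methanol
Conditions: camphor-10-sulfonic acid (10 mol %), CH2Cl2, 0 °C; quenched with Et3N as soon as 12 is consumed
Reagents that add atoms: none
Why: Acid-catalysed SN1 cycloetherification, in which the veratryl carbinol ionises to a stabilised benzylic cation that the C5 hydroxyl captures in a five-membered ring closure (the C9 hydroxyl could only form an oxetane), and C2 is re-formed with the aryl group trans to the C3 substituent, the less crowded arrangement reached under reversible ionisation, which should restore the (2S) configuration.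

Step 10
Reactants: 13 [(2S,3R,4R)-4-(3,4-dimethoxybenzyl)-2-(3,4-dimethoxyphenyl)oxolan-3-yl]methanol; 14 angelic acid, (2Z)-2-methylbut-2-enoic acid
Product: 15 leoligin, [(2S,3R,4R)-4-(3,4-dimethoxybenzyl)-2-(3,4-dimethoxyphenyl)oxolan-3-yl]methyl (2Z)-2-methylbut-2-enoate
Conditions: 14 (1.5 equiv), PPh3 (1.5 equiv), DIAD (1.5 equiv), THF, 0 °C to rt
Reagents that add atoms: none
Why: Mitsunobu esterification, in which the primary C9 hydroxyl is activated as an alkoxyphosphonium ion and displaced by the angelate anion at a non-stereogenic carbon, so the acid is never turned into an acyl electrophile or exposed to a nucleophilic amine and the (Z)-alkene should not isomerise to the tiglate.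

**Compound list**

1 | 4-(3,4-dimethoxyphenyl)-4-oxobutanoic acid | COc1ccc(C(=O)CCC(=O)O)cc1OC | starting material
2 | (4S)-4-(3,4-dimethoxyphenyl)-4-hydroxybutanoic acid | OC(=O)CC[C@H](O)c1ccc(OC)c(OC)c1 | intermediate (not isolated)
3 | (5S)-5-(3,4-dimethoxyphenyl)oxolan-2-one | O=C1CC[C@@H](c2ccc(OC)c(OC)c2)O1 | intermediate
4 | (5S)-5-(3,4-dimethoxyphenyl)-3-(phenylselanyl)oxolan-2-one, C3 epimers | O=C1C([Se]c2ccccc2)C[C@@H](c2ccc(OC)c(OC)c2)O1 | intermediate
5 | (5S)-5-(3,4-dimethoxyphenyl)-3-(phenylseleninyl)oxolan-2-one | O=C1C([Se](=O)c2ccccc2)C[C@@H](c2ccc(OC)c(OC)c2)O1 | intermediate (not isolated)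
6 | (5S)-5-(3,4-dimethoxyphenyl)furan-2(5H)-one | O=C1C=C[C@@H](c2ccc(OC)c(OC)c2)O1 | intermediate
7 | (3,4-dimethoxyphenyl)acetaldehyde | COc1ccc(CC=O)cc1OC | starting material
8 | tert-butyl{[2-(3,4-dimethoxyphenyl)ethenyl]oxy}dimethylsilane, E/Z mixture, E isomer drawn | COc1ccc(/C=C/O[Si](C)(C)C(C)(C)C)cc1OC | intermediate
9 | (1R,4S,5S)-6-[(tert-butyldimethylsilyl)oxy]-4,7-bis(3,4-dimethoxyphenyl)-3-oxabicyclo[3.2.0]heptan-2-one, C6 and C7 epimers | O=C1O[C@H](c3ccc(OC)c(OC)c3)[C@H]2C(O[Si](C)(C)C(C)(C)C)C(c3ccc(OC)c(OC)c3)[C@@H]12 | intermediate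
10 | (1R,4S,5R)-6-hydroxy-4,7-bis(3,4-dimethoxyphenyl)-3-oxabicyclo[3.2.0]heptan-2-one, C6 and C7 epimers | O=C1O[C@H](c3ccc(OC)c(OC)c3)[C@H]2C(O)C(c3ccc(OC)c(OC)c3)[C@@H]12 | intermediate
11 | (2S,3S,4R)-4-(3,4-dimethoxybenzyl)-2-(3,4-dimethoxyphenyl)-5-oxooxolane-3-carbaldehyde | O=C[C@H]1[C@@H](Cc2ccc(OC)c(OC)c2)C(=O)O[C@@H]1c1ccc(OC)c(OC)c1 | intermediate
12 | (2R,3R)-2-(3,4-dimethoxybenzyl)-3-[(S)-(3,4-dimethoxyphenyl)(hydroxy)methyl]butane-1,4-diol | OC[C@@H]([C@@H](Cc1ccc(OC)c(OC)c1)CO)[C@H](O)c1ccc(OC)c(OC)c1 | intermediate
13 | [(2S,3R,4R)-4-(3,4-dimethoxybenzyl)-2-(3,4-dimethoxyphenyl)oxolan-3-yl]methanol | OC[C@H]1[C@@H](Cc2ccc(OC)c(OC)c2)CO[C@@H]1c1ccc(OC)c(OC)c1 | intermediate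
14 | angelic acid, (2Z)-2-methylbut-2-enoic acid | C/C=C(/C)C(=O)O | starting material
15 | leoligin | C/C=C(/C)C(=O)OC[C@H]1[C@@H](Cc2ccc(OC)c(OC)c2)CO[C@@H]1c1ccc(OC)c(OC)c1 | target

**Step count**

Total: 10 steps. Longest linear sequence: 9 steps (steps 1, 2, 3, 5, 6, 7, 8, 9, 10); step 4 is a one-step side branch.

**Steps most likely to fail**

1. Step 5 (proposed new method). The short-lived enol ether triplet may relax by E/Z isomerisation faster than it is captured by 6. Homodimerisation of 8 may compete. Facial selectivity may be incomplete, which would later erode enantiopurity.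

   The fallback uses known chemistry only, sets out from 6 and returns at 11. It builds the two bonds one after the other. Benzophenone-sensitised photoaddition of 1,3-dioxolane (as solvent, 350 nm) should place a masked formyl group on C3 anti to the aryl group and give (4S,5S)-5-(3,4-dimethoxyphenyl)-4-(1,3-dioxolan-2-yl)oxolan-2-one F1. Lithium enolate aldol addition to 3,4-dimethoxybenzaldehyde (LiN(SiMe3)2, THF, −78 °C) should give the aldol adduct F2. Mesylation (MsCl, Et3N) gives the mesylate F3, and DBU eliminates it to the (E)-benzylidene lactone F4. Hydrogenation over palladium on carbon (rhodium on alumina if the benzylic lactone C–O bond proves labile) should add hydrogen to the face opposite the C3 substituent and give the 3,4-cis lactone acetal F5. Aqueous HCl in THF then releases aldehyde 11.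

2. Step 7. Oxidation of the arenes may divert into radical-cation cycloreversion of the cyclobutane. The β-acyloxy aldehyde may also epimerise at C3 or expel the C2 carboxylate under the collidine as it forms.

   The fallback sets out from 10 and returns at 13. It replaces the radical cleavage by a two-electron oxygen insertion. Dess–Martin oxidation should give the cyclobutanone F6. Baeyer–Villiger oxidation (mCPBA, NaHCO3, CH2Cl2, 0 °C) with migration of the benzylic C7' should give the bis-lactone F7, in which C9 and C7' are now linked through oxygen. LiAlH4 reduces it to the tetraol F8. Acid (camphorsulfonic acid, CH2Cl2) closes both oxolane rings to pinoresinol dimethyl ether F9. Hydrogenolysis of one of its two equivalent benzylic C–O bonds (H2, palladium on carbon, stopped at one equivalent) should give 13. Over-reduction to the ring-opened diol is the loss to watch.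

3. Step 9. The product may re-ionise under the acid, and the C2 cation may then be captured irreversibly by the electron-rich ring of the C4 benzyl group (aryltetralin formation). The trans selectivity at C2 may also be incomplete.

   The fallback sets out from 11 and returns at 13. It never breaks the C2–O bond, so the (2S) centre of the lactone is carried through. NaBH4 (MeOH, −20 °C, kept cold to avoid acyl migration) reduces only the aldehyde to the hydroxymethyl lactone F10. TBDPSCl and imidazole give the silyl ether F11. iBu2AlH (CH2Cl2, −78 °C) gives the lactol F12. Et3SiH with BF3·OEt2 at −78 °C reduces the lactol through the C5 oxocarbenium ion to the silyl-protected oxolane F13. Bu4NF then frees 13.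

**Further compounds**

F1 | step 5 | (4S,5S)-5-(3,4-dimethoxyphenyl)-4-(1,3-dioxolan-2-yl)oxolan-2-one | O1CCOC1[C@H]2CC(=O)O[C@@H]2c1ccc(OC)c(OC)c1
F2 | step 5 | (3R,4S,5S)-3-[(3,4-dimethoxyphenyl)(hydroxy)methyl]-5-(3,4-dimethoxyphenyl)-4-(1,3-dioxolan-2-yl)oxolan-2-one, carbinol epimers | O1CCOC1[C@H]2[C@H](C(O)c3ccc(OC)c(OC)c3)C(=O)O[C@@H]2c1ccc(OC)c(OC)c1
F3 | step 5 | methanesulfonate of F2 | O1CCOC1[C@H]2[C@H](C(OS(C)(=O)=O)c3ccc(OC)c(OC)c3)C(=O)O[C@@H]2c1ccc(OC)c(OC)c1
F4 | step 5 | (3E,4S,5S)-3-(3,4-dimethoxybenzylidene)-5-(3,4-dimethoxyphenyl)-4-(1,3-dioxolan-2-yl)oxolan-2-one | O1CCOC1[C@H]2/C(=C\c3ccc(OC)c(OC)c3)C(=O)O[C@@H]2c1ccc(OC)c(OC)c1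
F5 | step 5 | (3R,4S,5S)-3-(3,4-dimethoxybenzyl)-5-(3,4-dimethoxyphenyl)-4-(1,3-dioxolan-2-yl)oxolan-2-one | O1CCOC1[C@H]2[C@@H](Cc3ccc(OC)c(OC)c3)C(=O)O[C@@H]2c1ccc(OC)c(OC)c1
F6 | step 7 | (1R,4S,5S)-4,7-bis(3,4-dimethoxyphenyl)-3-oxabicyclo[3.2.0]heptane-2,6-dione, C7 epimers | O=C1O[C@H](c3ccc(OC)c(OC)c3)[C@H]2C(=O)C(c3ccc(OC)c(OC)c3)[C@@H]12
F7 | step 7 | (1S,4S,5S)-4,8-bis(3,4-dimethoxyphenyl)-3,7-dioxabicyclo[3.3.0]octane-2,6-dione, C8 epimers | O=C1O[C@H](c3ccc(OC)c(OC)c3)[C@H]2C(=O)OC(c3ccc(OC)c(OC)c3)[C@@H]12
F8 | step 7 | (2R,3R)-2,3-bis[(3,4-dimethoxyphenyl)(hydroxy)methyl]butane-1,4-diol, one carbinol (S), the other epimeric | OC[C@@H]([C@@H](C(O)c1ccc(OC)c(OC)c1)CO)[C@H](O)c1ccc(OC)c(OC)c1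
F9 | step 7 | (1S,3aR,4S,6aR)-1,4-bis(3,4-dimethoxyphenyl)tetrahydro-1H,3H-furo[3,4-c]furan (pinoresinol dimethyl ether) | O3C[C@H]1[C@@H]([C@H]3c2ccc(OC)c(OC)c2)CO[C@@H]1c1ccc(OC)c(OC)c1
F10 | step 9 | (3R,4R,5S)-3-(3,4-dimethoxybenzyl)-5-(3,4-dimethoxyphenyl)-4-(hydroxymethyl)oxolan-2-one | OC[C@H]1[C@@H](Cc2ccc(OC)c(OC)c2)C(=O)O[C@@H]1c1ccc(OC)c(OC)c1
F11 | step 9 | (3R,4R,5S)-4-{[(tert-butyldiphenylsilyl)oxy]methyl}-3-(3,4-dimethoxybenzyl)-5-(3,4-dimethoxyphenyl)oxolan-2-one | CC(C)(C)[Si](c1ccccc1)(c1ccccc1)OC[C@H]1[C@@H](Cc2ccc(OC)c(OC)c2)C(=O)O[C@@H]1c1ccc(OC)c(OC)c1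
F12 | step 9 | (3R,4R,5S)-4-{[(tert-butyldiphenylsilyl)oxy]methyl}-3-(3,4-dimethoxybenzyl)-5-(3,4-dimethoxyphenyl)oxolan-2-ol, anomers | CC(C)(C)[Si](c1ccccc1)(c1ccccc1)OC[C@H]1[C@@H](Cc2ccc(OC)c(OC)c2)C(O)O[C@@H]1c1ccc(OC)c(OC)c1
F13 | step 9 | tert-butyl{[(2S,3R,4R)-4-(3,4-dimethoxybenzyl)-2-(3,4-dimethoxyphenyl)oxolan-3-yl]methoxy}diphenylsilane | CC(C)(C)[Si](c1ccccc1)(c1ccccc1)OC[C@H]1[C@@H](Cc2ccc(OC)c(OC)c2)CO[C@@H]1c1ccc(OC)c(OC)c1
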